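**Retrosynthetic overview**
1. 25 ⇒ 22: remove C17 (aldol with CH2O at C16, the only enolisable carbon) and the silyl group.
2. 22 ⇒ 20: one-carbon ring expansion of a tethered cyclobutanone by the α-diazo-δ-lactone carbon C8 (C8–C15 addition, 1,2-shift of C14, loss of N2). Rings C and D, C8 and C13 form in one step.
3. 20 ⇒ 17 ⇒ 15: diazo transfer. The δ-lactone (C20–O–C7) comes from reduction and oxidative lactonisation.
4. 15 ⇒ 6 + 14: an iminium Michael addition makes C9–C10 (quaternary C10, tertiary C9).
5. 6 ⇒ 1 + 2 + 4 (Knoevenagel, enamine Michael, aldol condensation); 14 ⇒ 7 + 8 + 13. Ring order: A, then the lactone, then C and D together.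

Assumption: atom labels C1–C20 follow ent-kaurane numbering (C6 and C7 are the seco termini), and aldehyde 1 is bought in its silyl-protected form.

**Step 1**
Reactants: 1 2-[(tert-butyldiphenylsilyl)oxy]acetaldehyde; 2 methyl acetoacetate
Product: 3 methyl 2-acetyl-4-[(tert-butyldiphenylsilyl)oxy]but-2-enoate (E/Z mixture)
Conditions: piperidine (10 mol %), AcOH (10 mol %), 4 Å MS, CH2Cl2, 0 °C → rt
Reagents that add atoms: none
Why: Knoevenagel condensation of the aldehyde at the active methylene of 2 joins C5 to C10; no stereocentre forms and both alkene isomers converge in step 2.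

**Step 2**
Reactants: 3 methyl 2-acetyl-4-[(tert-butyldiphenylsilyl)oxy]but-2-enoate; 4 isobutyraldehyde
Product: 6 methyl (1S,6S)-6-{[(tert-butyldiphenylsilyl)oxy]methyl}-5,5-dimethyl-2-oxocyclohex-3-ene-1-carboxylate, via keto aldehyde Michael adduct 5 (not isolated)
Conditions: 1-[(1R,2R)-2-aminocyclohexyl]-3-[3,5-bis(trifluoromethyl)phenyl]thiourea (20 mol %), PhCO2H (10 mol %), toluene, rt; then TsOH·H2O (30 mol %), 80 °C
Reagents that add atoms: none
Why: Enamine-catalysed Michael addition of the α,α-disubstituted aldehyde to the doubly activated alkene (the thiourea binds the 1,3-dicarbonyl and the chiral enamine attacks one face of C5, setting C5; the catalyst antipode is used if the sense proves opposite), then acid-catalysed intramolecular aldol condensation of the methyl ketone onto the neopentyl aldehyde (Robinson-type annulation) closes ring A, and C10 equilibrates to the trans ester.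

**Step 3**
Reactants: 7 hexa-1,5-diene (4 equiv); 8 N,N-dimethylacetamide
Product: 11 3-(but-3-en-1-yl)cyclobutan-1-one, via keteniminium triflate 9 (not isolated), via cyclobutaniminium triflate 10 (not isolated)
Conditions: Tf2O, 2,4,6-collidine, ClCH2CH2Cl, reflux; then aq NaHCO3, rt
Reagents that add atoms: water, O
Why: Ghosez keteniminium–alkene [2+2] cycloaddition; the electrophilic central carbon bonds to the terminal CH2, so the 3-substituted ring forms, excess diene limits the reaction to the mono-adduct, and no stereocentre is created.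

**Step 4**
Reactants: 11 3-(but-3-en-1-yl)cyclobutan-1-one
Product: 12 2-(but-3-en-1-yl)-5,8-dioxaspiro[3.4]octane
Conditions: ethylene glycol, TsOH·H2O (2 mol %), toluene, Dean–Stark, reflux
Reagents that add atoms: ethylene glycol, OCCO
Why: Acid-catalysed ketalisation, favoured for a cyclobutanone by relief of angle strain at the sp2 carbon, masks the ketone against hydride and amide base.

**Step 5**
Reactants: 12 2-(but-3-en-1-yl)-5,8-dioxaspiro[3.4]octane; 13 (E)-crotonaldehyde (4 equiv)
Product: 14 (E)-5-(5,8-dioxaspiro[3.4]octan-2-yl)pent-2-enal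
Conditions: second-generation Hoveyda–Grubbs catalyst RuCl2(H2IMes)(=CH-C6H4-2-OiPr) (3 mol %), CH2Cl2, 40 °C
Reagents that add atoms: none
Why: Olefin cross metathesis of a terminal alkene with an electron-poor partner gives the E-enal selectively and brings in C7 and C8.

**Step 6**
Reactants: 6 methyl (1S,6S)-6-{[(tert-butyldiphenylsilyl)oxy]methyl}-5,5-dimethyl-2-oxocyclohex-3-ene-1-carboxylate; 14 (E)-5-(5,8-dioxaspiro[3.4]octan-2-yl)pent-2-enal
Product: 15 (5R,9R,10R)-aldehyde methyl 6-{[(tert-butyldiphenylsilyl)oxy]methyl}-1-[1-(5,8-dioxaspiro[3.4]octan-2-yl)-5-oxopentan-3-yl]-5,5-dimethyl-2-oxocyclohex-3-ene-1-carboxylate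
Conditions: (S)-2-[diphenyl(trimethylsilyloxy)methyl]pyrrolidine (20 mol %), PhCO2H (20 mol %), toluene, 0 °C → rt
Reagents that add atoms: none
Why: Iminium-catalysed Michael addition (Jørgensen–Hayashi catalyst) of a cyclic β-keto ester; the (S)-catalyst shields one face of the E,s-trans iminium and fixes C9, while the enol of 6 reacts anti to its pseudo-axial C5 side chain, so C9 ends trans and the C20 ester cis to C6 at the new quaternary C10.

**Step 7**
Reactants: 15 (5R,9R,10R)-aldehyde
Product: 16 (5R,9R,10S)-triol with C1 allylic alcohol (epimer mixture), C20H2OH and C7H2OH; ketal and silyl ether retained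
Conditions: LiAlH4, Et2O, 0 °C → rt; H2O/NaOH work-up
Reagents that add atoms: none
Why: Hydride reduction of the aldehyde, the ester and the enone (1,2-mode) brings C20 to the alcohol level; the new C1 carbinol centre is irrelevant because it is removed in step 8.

**Step 8**
Reactants: 16 (5R,9R,10S)-triol
Product: 17 (5R,6S,11R)-11-{[(tert-butyldiphenylsilyl)oxy]methyl}-5-[2-(5,8-dioxaspiro[3.4]octan-2-yl)ethyl]-10,10-dimethyl-2-oxaspiro[5.5]undec-8-ene-3,7-dione
Conditions: nPr4N[RuO4] (10 mol %), NMO (6 equiv), 4 Å MS, CH2Cl2, rt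
Reagents that add atoms: none
Why: Ley–Griffith oxidation with oxidative lactonisation; the unhindered C7 alcohol is oxidised first, the neopentyl C20–OH traps the aldehyde as a six-membered lactol that goes on to the δ-lactone, and the allylic C1 alcohol returns to the enone.

**Step 9**
Reactants: 17 spirolactone enone ketal
Product: 20 (5S,6S,11R)-11-{[(tert-butyldiphenylsilyl)oxy]methyl}-4-diazo-10,10-dimethyl-5-[2-(3-oxocyclobutyl)ethyl]-2-oxaspiro[5.5]undec-8-ene-3,7-dione, via trifluoroacetyl lactone ketal 18 (not isolated), via trifluoroacetyl keto lactone 19 (not isolated)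
Conditions: LiN(SiMe3)2, THF, −78 °C; CF3CO2CH2CF3; 1 M HCl, THF, rt; crude, then MsN3, Et3N, H2O, MeCN, rt
Reagents that add atoms: methanesulfonyl azide, CS(=O)(=O)N=[N+]=[N-]; water, O; 2,2,2-trifluoroethyl trifluoroacetate, O=C(OCC(F)(F)F)C(F)(F)F (its atoms stay only in 18 and 19)
Why: Danheiser detrifluoroacetylative diazo transfer; C8 is the only acidic carbon while the ketone is masked, the acidic work-up frees the cyclobutanone before any diazo group is present, and the mild Et3N transfer touches only the activated C8, with no stereocentre affected.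

**Step 10**
Reactants: 20 α-diazo-δ-lactone carrying the 2-(3-oxocyclobutyl)ethyl chain at C9
Product: 22 (5R,8S,9S,10S,13R)-tetracyclic β-keto lactone (6-O-TBDPS-1,15-dioxo-17-nor-6,7-seco-ent-kaur-2-en-7,20-olide with C16H2), via diazonium alkoxide betaine 21 (not isolated)
Conditions: Sc(OTf)3 (10 mol %), 4 Å MS, CH2Cl2 (0.01 M), −20 °C → rt
Reagents that add atoms: none
Why: Proposed new method: an intramolecular Lewis-acid-catalysed diazo–ketone homologation in which the fully substituted α-diazo-δ-lactone carbon C8 adds through a seven-membered transition state to its own Sc-activated, strained cyclobutanone carbon C15 from the only face the C9 tether allows (syn to C11), giving betaine 21 in which one of the two equivalent cyclobutane CH2–C15 bonds lies antiperiplanar to C8–N2+ and migrates with inversion at C8 and loss of N2 (about 20 kcal/mol of ring strain released), so that C8–C15 and C8–C14, rings C and D, the quaternary (8S) centre and (13R) are set at once with C14 syn and C15 anti to C11 as in the target, and no regiochemical question arises because both α-carbons are equivalent; the closest known reaction type is the intermolecular Tiffeneau–Demjanov-type (Büchner–Curtius–Schlotterbeck) ring expansion of cycloalkanones with α-alkyl-α-diazo esters under BF3·OEt2 or Sc(OTf)3, which has not been used intramolecularly to build a bridged bicyclo[3.2.1]octane.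

**Step 11**
Reactants: 22 tetracyclic β-keto lactone; 23 formaldehyde (monomer in THF, from cracked paraformaldehyde)
Product: 24 (5R,8S,9S,10S,13R,16R)-16-(hydroxymethyl) β-keto lactone, 6-O-TBDPS ether of the target
Conditions: LiN(SiMe3)2, THF, −78 °C; CH2O, −78 °C; AcOH quench
Reagents that add atoms: none
Why: Kinetic lithium enolate aldol addition; C16 is the only enolisable carbon in 22, and formaldehyde approaches the ring D enolate from the exo face (anti to the C9–C11–C12 bridge), giving the (16R) exo-CH2OH, which is also the less crowded epimer.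

**Step 12**
Reactants: 24 6-O-TBDPS ether of the target
Product: 25 CNP0505075.1 (5R,8S,9S,10S,13R,16R)
Conditions: HF·pyridine, pyridine/THF, 0 °C → rt
Reagents that add atoms: none
Why: Fluoride-mediated desilylation under weakly acidic conditions spares the β-hydroxy ketone, the enone and the lactone, and no stereocentre is touched.

**Compound list**
1 | 2-[(tert-butyldiphenylsilyl)oxy]acetaldehyde | O=CCO[Si](c1ccccc1)(c1ccccc1)C(C)(C)C | starting material
2 | methyl acetoacetate | CC(=O)CC(=O)OC | starting material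
3 | methyl 2-acetyl-4-[(tert-butyldiphenylsilyl)oxy]but-2-enoate (E/Z mixture) | CC(=O)C(=CCO[Si](c1ccccc1)(c1ccccc1)C(C)(C)C)C(=O)OC | intermediate
4 | isobutyraldehyde | CC(C)C=O | starting material
5 | methyl (3S)-2-acetyl-3-{[(tert-butyldiphenylsilyl)oxy]methyl}-4,4-dimethyl-5-oxopentanoate (C2 epimers) | CC(=O)C(C(=O)OC)[C@H](CO[Si](c1ccccc1)(c1ccccc1)C(C)(C)C)C(C)(C)C=O | intermediate (not isolated)
6 | methyl (1S,6S)-6-{[(tert-butyldiphenylsilyl)oxy]methyl}-5,5-dimethyl-2-oxocyclohex-3-ene-1-carboxylate (trans; C1 epimerisable) | CC1(C)C=CC(=O)[C@@H](C(=O)OC)[C@@H]1CO[Si](c1ccccc1)(c1ccccc1)C(C)(C)C | intermediate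
7 | hexa-1,5-diene | C=CCCC=C | starting material
8 | N,N-dimethylacetamide | CC(=O)N(C)C | starting material
9 | N,N-dimethylketeniminium triflate | C=C=[N+](C)C.[O-]S(=O)(=O)C(F)(F)F | intermediate (not isolated)
10 | 3-(but-3-en-1-yl)-N,N-dimethylcyclobutan-1-iminium triflate | C=CCCC1CC(=[N+](C)C)C1.[O-]S(=O)(=O)C(F)(F)F | intermediate (not isolated)
11 | 3-(but-3-en-1-yl)cyclobutan-1-one | C=CCCC1CC(=O)C1 | intermediate
12 | 2-(but-3-en-1-yl)-5,8-dioxaspiro[3.4]octane | C=CCCC1CC2(C1)OCCO2 | intermediate
13 | (E)-crotonaldehyde | C/C=C/C=O | starting material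
14 | (E)-5-(5,8-dioxaspiro[3.4]octan-2-yl)pent-2-enal | O=C/C=C/CCC1CC2(C1)OCCO2 | intermediate
15 | (5R,9R,10R)-Michael adduct aldehyde | CC1(C)C=CC(=O)[C@]([C@@H](CC=O)CCC2CC3(C2)OCCO3)(C(=O)OC)[C@@H]1CO[Si](c1ccccc1)(c1ccccc1)C(C)(C)C | intermediate
16 | (5R,9R,10S)-triol (C1 epimers) | CC1(C)C=CC(O)[C@]([C@@H](CCO)CCC2CC3(C2)OCCO3)(CO)[C@@H]1CO[Si](c1ccccc1)(c1ccccc1)C(C)(C)C | intermediate
17 | (5R,9R,10S)-spirolactone enone ketal | CC1(C)C=CC(=O)[C@]2(COC(=O)C[C@H]2CCC2CC3(C2)OCCO3)[C@@H]1CO[Si](c1ccccc1)(c1ccccc1)C(C)(C)C | intermediate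
18 | 8-trifluoroacetyl spirolactone ketal (C8 enolisable) | CC1(C)C=CC(=O)[C@]2(COC(=O)C(C(=O)C(F)(F)F)[C@H]2CCC2CC3(C2)OCCO3)[C@@H]1CO[Si](c1ccccc1)(c1ccccc1)C(C)(C)C | intermediate (not isolated)
19 | 8-trifluoroacetyl spirolactone with free cyclobutanone | CC1(C)C=CC(=O)[C@]2(COC(=O)C(C(=O)C(F)(F)F)[C@H]2CCC2CC(=O)C2)[C@@H]1CO[Si](c1ccccc1)(c1ccccc1)C(C)(C)C | intermediate (not isolated)
20 | (5R,9S,10S)-8-diazo spirolactone with free cyclobutanone | CC1(C)C=CC(=O)[C@]2(COC(=O)C(=[N+]=[N-])[C@H]2CCC2CC(=O)C2)[C@@H]1CO[Si](c1ccccc1)(c1ccccc1)C(C)(C)C | intermediate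
21 | bicyclo[4.1.1]octane-type C15-oxido C8-diazonium betaine (Sc-bound) | CC1(C)C=CC(=O)[C@]2(COC(=O)[C@]3([N+]#N)[C@H]2CCC2CC3([O-])C2)[C@@H]1CO[Si](c1ccccc1)(c1ccccc1)C(C)(C)C | intermediate (not isolated)
22 | (5R,8S,9S,10S,13R)-tetracyclic β-keto lactone, 6-O-TBDPS, C16H2 | CC1(C)C=CC(=O)[C@]2(COC(=O)[C@@]34C[C@@H](CC[C@H]32)CC4=O)[C@@H]1CO[Si](c1ccccc1)(c1ccccc1)C(C)(C)C | intermediate
23 | formaldehyde | C=O | starting material
24 | (16R)-16-hydroxymethyl β-keto lactone, 6-O-TBDPS | CC1(C)C=CC(=O)[C@]2(COC(=O)[C@@]34C[C@@H](CC[C@H]32)[C@H](CO)C4=O)[C@@H]1CO[Si](c1ccccc1)(c1ccccc1)C(C)(C)C | intermediate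
25 | CNP0505075.1 | CC1(C)C=CC(=O)[C@]2(COC(=O)[C@@]34C[C@@H](CC[C@H]32)[C@H](CO)C4=O)[C@@H]1CO | target

**Total steps:** 12. **Longest linear sequence:** 10 (steps 3–12, from 7 and 8).

**Three steps most likely to fail**

1. **Step 10 (the new step).**
   - Risks: the seven-membered approach to C15 may be slow. Competing paths are a 1,2-hydride shift from C9 giving the unsaturated lactone, and collapse of 21 to the spiro-epoxide.
   - Fallback, known chemistry only, sets out from 17 and comes back at 22.
   - Acid hydrolysis (1 M HCl, THF) gives keto lactone F1.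
   - A catalyst-controlled desymmetrising Baeyer–Villiger oxidation of the 3-substituted cyclobutanone (chiral BINOL-phosphoric acid, 30 % H2O2, CHCl3, −40 °C) gives (13S)-butyrolactone F2, in which the two ring methylenes are differentiated as C14–O and C16–C15(=O).
   - TMSCl/NaI in MeCN, then MeOH, opens it to iodo ester F3.
   - LiN(SiMe3)2 closes ring C by intramolecular alkylation of the δ-lactone enolate (C8–C14) to tricyclic lactone ester F4.
   - KN(SiMe3)2 (THF, −78 → 0 °C) closes ring D by Dieckmann condensation (C8–C15) to 22.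

2. **Step 6.**
   - Risks: the nucleophilic carbon C10 is flanked by the substituted C5 and sits one carbon from the quaternary C4. Addition to a β-alkyl enal may therefore be slow or reversible, and the catalyst's preferred C9 face may be mismatched with the substrate's preferred C10 face.
   - Fallback sets out from 6 and 12 and comes back at 16.
   - Cross metathesis of 12 with allyl methyl carbonate gives allylic carbonate F5.
   - Branched-selective allylic alkylation of 6 ([Ir(cod)Cl]2, chiral phosphoramidite, TBD, LiOtBu, THF) gives vinyl keto ester F6, with the C9 configuration set by the catalyst.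
   - LiAlH4 gives diol F7.
   - 9-BBN then NaBO3 hydroborates only the terminal vinyl group to give 16.

3. **Step 2.**
   - Risks: alkylidene acetoacetates are weaker acceptors than the nitroalkenes and maleimides for which this catalyst class is established. The E/Z mixture may also erode the enantioselectivity.
   - Fallback sets out from 3 and 4 and comes back at 5.
   - Compound 4 is converted (TMSCl, Et3N, DMF, 80 °C) into silyl enol ether F8.
   - F8 is added to 3 in a Mukaiyama–Michael reaction under a chelating chiral Lewis acid of divalent copper, Cu(SbF6)2·(S,S)-tBu-box (10 mol %), with (CF3)2CHOH in CH2Cl2 at −78 → −20 °C. The two-point binding of the 1,3-dicarbonyl fixes the C5 face.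
   - The resulting 5 is cyclised with TsOH as in step 2.

**Further compounds**
F1 | step 10 | (5R,9R,10S)-spirolactone enone with free cyclobutanone | CC1(C)C=CC(=O)[C@]2(COC(=O)C[C@H]2CCC2CC(=O)C2)[C@@H]1CO[Si](c1ccccc1)(c1ccccc1)C(C)(C)C
F2 | step 10 | (13S)-β-substituted γ-butyrolactone from Baeyer–Villiger oxidation | CC1(C)C=CC(=O)[C@]2(COC(=O)C[C@H]2CC[C@@H]2COC(=O)C2)[C@@H]1CO[Si](c1ccccc1)(c1ccccc1)C(C)(C)C
F3 | step 10 | (13S)-iodo ester with C14H2I and C16H2CO2Me | CC1(C)C=CC(=O)[C@]2(COC(=O)C[C@H]2CC[C@H](CI)CC(=O)OC)[C@@H]1CO[Si](c1ccccc1)(c1ccccc1)C(C)(C)C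
F4 | step 10 | ring C-closed tricyclic lactone ester (C8 epimers, 13R) | CC1(C)C=CC(=O)[C@]2(COC(=O)C3C[C@H](CC(=O)OC)CC[C@H]32)[C@@H]1CO[Si](c1ccccc1)(c1ccccc1)C(C)(C)C
F5 | step 6 | (E)-5-(5,8-dioxaspiro[3.4]octan-2-yl)pent-2-en-1-yl methyl carbonate | COC(=O)OC/C=C/CCC1CC2(C1)OCCO2
F6 | step 6 | (5R,9R,10R)-branched allylation product with vinyl at C9 | CC1(C)C=CC(=O)[C@]([C@@H](C=C)CCC2CC3(C2)OCCO3)(C(=O)OC)[C@@H]1CO[Si](c1ccccc1)(c1ccccc1)C(C)(C)C
F7 | step 6 | (5R,9R,10S)-vinyl diol (C1 epimers) | CC1(C)C=CC(O)[C@]([C@@H](C=C)CCC2CC3(C2)OCCO3)(CO)[C@@H]1CO[Si](c1ccccc1)(c1ccccc1)C(C)(C)C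
F8 | step 2 | trimethyl[(2-methylprop-1-en-1-yl)oxy]silane | CC(C)=CO[Si](C)(C)C
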